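## Retrosynthetic overview

- The route rests on one feature: C7 is the β-carbon of the α-methylene-γ-lactone (C11=C13 exocyclic, C12 on O6) and its neighbour C8 carries the only acylated oxygen. C7–C8 is therefore cut to a C13 bromide on a preformed butenolide and a C8 aldehyde (SE2' Barbier allylation).
- After ring closure: the free C8 hydroxyl takes the (R)-2-methylbutanoate, C14 is unmasked and oxidised, and the silyl ethers are removed.
- Seco-aldehyde 30: the butenolide comes from an O6 2-(silyloxymethyl)acrylate by RCM, and C3–C4 from a B-alkyl Suzuki coupling of vinyl iodide 6 with diene 18.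
- Both trisubstituted alkenes (C3 cis to C6, C2 cis to C9) come from 2-butyne-1,4-diol by hydroxyl-directed trans-hydroalumination and iodination. C6 is set by catalytic asymmetric vinylation of an enal, C9 by CBS reduction.
- Ring order: five-membered lactone first (step 17), ten-membered carbocycle second (step 22).

Key step: step 22

Remark: germacranolide numbering is used for all intermediates (C12 lactone carbonyl on O6, C13 exocyclic methylene, C14 on C10, C15 on C4), and the facial sense of steps 4 and 11 is taken from the accepted models for (−)-MIB-catalysed organozinc addition and for the (S)-CBS catalyst.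

## Route

Step 1
Reactants: 1 2-butyne-1,4-diol
Product: 2 4-(tert-butyldiphenylsilyloxy)but-2-yn-1-ol
Conditions: NaH (1.0 equiv), THF, 0 °C; TBDPSCl (1.0 equiv), 0 °C → rt; diol in threefold excess
Reagents that add atoms: tert-butyl(chloro)diphenylsilane, CC(C)(C)[Si](Cl)(c1ccccc1)c1ccccc1
Why: O-silylation of the sparingly soluble monosodium alkoxide of a symmetrical diol should stop at the mono-ether and differentiates the two ends of the C6–C5–C4–C15 unit.

Step 2
Reactants: 2 4-(tert-butyldiphenylsilyloxy)but-2-yn-1-ol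
Product: 4 (Z)-4-(tert-butyldiphenylsilyloxy)-3-iodobut-2-en-1-ol, via sodium alkenylalanate 3 (not isolated)
Conditions: NaAlH2(OCH2CH2OCH3)2 (Red-Al, 1.5 equiv), THF, 0 °C; then I2, −78 → 0 °C; Rochelle salt work-up
Reagents that add atoms: iodine, II
Why: Hydroxyl-directed trans-hydroalumination of the propargylic alcohol puts hydride on C5 and aluminium on C4 in a five-membered alanate, and iododealumination with retention gives the vinyl iodide with iodine cis to C6, which fixes the later C3/C6 cis geometry of the C4=C5 alkene.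

Step 3
Reactants: 4 (Z)-4-(tert-butyldiphenylsilyloxy)-3-iodobut-2-en-1-ol
Product: 5 (Z)-4-(tert-butyldiphenylsilyloxy)-3-iodobut-2-enal
Conditions: activated MnO2 (15 equiv), CH2Cl2, rt
Reagents that add atoms: none
Why: MnO2 oxidation of a primary allylic alcohol should give the enal without touching the vinyl iodide or the alkene geometry.

Step 4
Reactants: 5 (Z)-4-(tert-butyldiphenylsilyloxy)-3-iodobut-2-enal
Product: 6 (3S,4Z)-6-(tert-butyldiphenylsilyloxy)-5-iodohexa-1,4-dien-3-ol
Conditions: Zn(CH=CH2)2 (2.0 equiv), (−)-MIB (10 mol %), toluene, −10 °C; aq. NH4Cl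
Reagents that add atoms: divinylzinc, C=C[Zn]C=C
Why: Amino-alcohol-catalysed enantioselective organozinc addition to an aldehyde, in which (−)-MIB is expected to direct the vinyl group to the face that corresponds to the Si face of benzaldehyde, setting C6 with O, C5 and C7 arranged as in the target (descriptor S here, R once the lactone exists).

Step 5
Reactants: 1 2-butyne-1,4-diol
Product: 7 4-(tert-butyldimethylsilyloxy)but-2-yn-1-ol
Conditions: NaH (1.0 equiv), THF, 0 °C; TBSCl (1.0 equiv), 0 °C → rt; diol in threefold excess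
Reagents that add atoms: tert-butyl(chloro)dimethylsilane, CC(C)(C)[Si](C)(C)Cl
Why: The same monosilylation through the monosodium alkoxide gives the C2–C1–C10–C14 unit with O14 protected.

Step 6
Reactants: 7 4-(tert-butyldimethylsilyloxy)but-2-yn-1-ol
Product: 9 (Z)-4-(tert-butyldimethylsilyloxy)-3-iodobut-2-en-1-ol, via sodium alkenylalanate 8 (not isolated)
Conditions: NaAlH2(OCH2CH2OCH3)2 (1.5 equiv), THF, 0 °C; then I2, −78 → 0 °C; Rochelle salt work-up
Reagents that add atoms: iodine, II
Why: Hydroxyl-directed trans-hydroalumination and iodination as in step 2 place iodine on C10 cis to C2, so that the carbon later attached at C10 (C9) is cis to C2.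

Step 7
Reactants: 9 (Z)-4-(tert-butyldimethylsilyloxy)-3-iodobut-2-en-1-ol
Product: 10 (Z)-4-(tert-butyldimethylsilyloxy)-3-iodobut-2-enal
Conditions: activated MnO2 (15 equiv), CH2Cl2, rt
Reagents that add atoms: none
Why: Allylic oxidation with MnO2 as in step 3 gives the C2 aldehyde.

Step 8
Reactants: 10 (Z)-4-(tert-butyldimethylsilyloxy)-3-iodobut-2-enal
Product: 11 (Z)-tert-butyl[(2-iodopenta-2,4-dien-1-yl)oxy]dimethylsilane
Conditions: Ph3PCH3Br, KOtBu, THF, 0 °C; then 10, −78 → 0 °C
Reagents that add atoms: methyltriphenylphosphonium bromide, [Br-].C[P+](c1ccccc1)(c1ccccc1)c1ccccc1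
Why: Wittig methylenation of the enal adds C3 as a terminal alkene and leaves the vinyl iodide and its geometry untouched.

Step 9
Reactants: 12 2-chloro-N-methoxy-N-methylacetamide; 13 4-methoxybenzyl alcohol
Product: 14 N-methoxy-2-[(4-methoxybenzyl)oxy]-N-methylacetamide
Conditions: NaH, THF, 0 °C; then 12, Bu4NI (cat.), 0 °C → rt
Reagents that add atoms: none
Why: Williamson etherification (SN2 of the alkoxide on the α-chloro amide) gives the C8–C9 building block with O8 already as its PMB ether.

Step 10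
Reactants: 11 (Z)-iododiene; 14 N-methoxy-2-[(4-methoxybenzyl)oxy]-N-methylacetamide
Product: 16 (3Z)-3-[(tert-butyldimethylsilyloxy)methyl]-1-[(4-methoxybenzyl)oxy]hexa-3,5-dien-2-one, via dienyllithium 15 (not isolated)
Conditions: t-BuLi (2.05 equiv), Et2O, −78 °C; then 14, −78 °C; cold AcOH/aq. NH4Cl quench
Reagents that add atoms: none
Why: Iodine–lithium exchange with retention gives the dienyllithium, whose addition to the Weinreb amide stops at the chelated tetrahedral adduct and releases the ketone on work-up (Weinreb ketone synthesis), forming C9–C10 with C9 cis to C2.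

Step 11
Reactants: 16 (3Z)-dienone
Product: 17 (2S,3Z)-3-[(tert-butyldimethylsilyloxy)methyl]-1-[(4-methoxybenzyl)oxy]hexa-3,5-dien-2-ol
Conditions: (S)-2-methyl-CBS-oxazaborolidine (0.2 equiv), catecholborane (1.5 equiv), toluene, −78 °C; MeOH quench
Reagents that add atoms: none
Why: Corey–Bakshi–Shibata reduction in which the α-branched dienyl group is the large and CH2OPMB the small substituent, so the (S)-catalyst should give the 9S carbinol, while catecholborane at −78 °C should leave the diene alone.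

Step 12
Reactants: 17 (2S,3Z)-dienol
Product: 18 (9S)-diene: C3H2=C2H–C1H=C10(CH2OTBS)–C9H(OTBS)–C8H2OPMB (C2 cis to C9)
Conditions: TBSOTf, 2,6-lutidine, CH2Cl2, −78 °C
Reagents that add atoms: tert-butyldimethylsilyl trifluoromethanesulfonate, CC(C)(C)[Si](C)(C)OS(=O)(=O)C(F)(F)F
Why: Silylation of the secondary allylic alcohol with the silyl triflate under buffered conditions protects O9 for the rest of the route.

Step 13
Reactants: 18 (9S)-diene; 6 (3S,4Z)-vinyl iodide carbinol
Product: 20 (6S,9S)-coupled dienol (C6–OH free; vinyl on C6; C3 cis to C6; C2 cis to C9; O8 PMB; O9 TBS; O14 TBS; O15 TBDPS), via C3 alkyl-9-BBN borane 19 (not isolated)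
Conditions: 9-BBN (1.0 equiv per 18), THF, 0 °C → rt; then 6 (0.8 equiv), Pd(dppf)Cl2 (5 mol %), AsPh3, Cs2CO3, DMF/H2O, rt
Reagents that add atoms: none
Why: 9-BBN adds anti-Markovnikov to the terminal alkene of the diene (boron on C3), and B-alkyl Suzuki–Miyaura coupling with the vinyl iodide proceeds with retention, forming C3–C4 with C3 cis to C6 while tolerating the free hydroxyl.

Step 14
Reactants: 21 ethyl 2-(hydroxymethyl)acrylate
Product: 22 2-(hydroxymethyl)acrylic acid
Conditions: LiOH·H2O, THF/H2O, 0 °C → rt; 1 M HCl to pH 2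
Reagents that add atoms: lithium hydroxide, [Li+].[OH-]
Why: Saponification of the ethyl ester gives the free acid that carries C11, C12 and C13.

Step 15
Reactants: 22 2-(hydroxymethyl)acrylic acid
Product: 24 2-[(triethylsilyloxy)methyl]acrylic acid, via bis(triethylsilyl) derivative 23 (not isolated)
Conditions: TESCl (2.2 equiv), imidazole, CH2Cl2, 0 °C; then K2CO3 (cat.), MeOH, 0 °C, 15 min; pH 5 work-up
Reagents that add atoms: chlorotriethylsilane, CC[Si](Cl)(CC)CC
Why: Silylation of both hydroxyl and carboxyl followed by selective methanolysis of the much more labile silyl ester leaves the triethylsilyl ether acid.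

Step 16
Reactants: 20 (6S,9S)-coupled dienol; 24 2-[(triethylsilyloxy)methyl]acrylic acid
Product: 25 (6S,9S)-O6 2-[(triethylsilyloxy)methyl]acrylate of 20
Conditions: DCC, DMAP (cat.), CH2Cl2, 0 °C → rt
Reagents that add atoms: none
Why: Steglich esterification acylates the secondary bis-allylic alcohol under neutral conditions that should not ionise it.

Step 17
Reactants: 25 (6S,9S)-acrylate
Product: 26 (6R,9S)-butenolide with C13–OTES (C7=C11 in the lactone; O8 PMB; O9 TBS; O14 TBS; O15 TBDPS)
Conditions: second-generation Grubbs catalyst RuCl2(H2IMes)(PCy3)(=CHPh) (10 mol %), toluene (3 mM), 80 °C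
Reagents that add atoms: none
Why: In this ring-closing metathesis the catalyst loads on the only monosubstituted alkene (C7) and closes the five-membered ring on the 1,1-disubstituted acrylate alkene with loss of ethene, whereas the two trisubstituted alkenes would have to release a hindered disubstituted alkylidene and should react much more slowly.

Step 18
Reactants: 26 (6R,9S)-butenolide C13 silyl ether
Product: 27 (6R,9S)-3-(hydroxymethyl)butenolide
Conditions: PPTS (0.2 equiv), MeOH/CH2Cl2, 0 °C
Reagents that add atoms: none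
Why: Acid-catalysed methanolysis should cleave the primary triethylsilyl ether much faster than the tert-butyldimethylsilyl and tert-butyldiphenylsilyl ethers.

Step 19
Reactants: 27 (6R,9S)-3-(hydroxymethyl)butenolide
Product: 28 (6R,9S)-3-(bromomethyl)butenolide with O8 PMB
Conditions: CBr4, PPh3, CH2Cl2, 0 °C
Reagents that add atoms: tetrabromomethane, BrC(Br)(Br)Br
Why: Appel bromination converts the primary allylic alcohol into the C13 bromide under neutral conditions.

Step 20
Reactants: 28 (6R,9S)-3-(bromomethyl)butenolide PMB ether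
Product: 29 (6R,9S)-C8 primary alcohol
Conditions: DDQ, CH2Cl2/pH 7 phosphate buffer, 0 °C → rt
Reagents that add atoms: none
Why: Oxidative PMB cleavage with DDQ under buffered neutral conditions frees O8 without disturbing the allylic bromide or the silyl ethers.

Step 21
Reactants: 29 (6R,9S)-C8 alcohol
Product: 30 (6R,9S)-seco-aldehyde: C8 aldehyde tethered to the 3-(bromomethyl)butenolide
Conditions: Dess–Martin periodinane, CH2Cl2, 0 °C → rt; used crude
Reagents that add atoms: none
Why: Dess–Martin oxidation gives the α-silyloxy aldehyde under non-basic conditions that should not epimerise C9 or displace the bromide.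

Step 22
Reactants: 30 (6R,9S)-seco-aldehyde
Product: 32 ten-membered germacranolide core with free C8–OH (6R,7R,8R,9S by CIP; spatially as in the target), via allylchromium dichloride 31 (not isolated)
Conditions: CrCl2 (8 equiv), THF, 25 °C; 30 added by syringe pump over 10 h (final 2 mM); aq. NH4Cl work-up
Reagents that add atoms: none
Why: Two equivalents of CrCl2 reduce the C13–Br bond to the allylchromium dichloride 31 (trivalent chromium), whose γ-carbon C7 adds to the C8 aldehyde through a six-membered chair transition state with allylic transposition (SE2'), forming C7–C8 and the exocyclic C11=C13 alkene. The closest known reaction type is the Nozaki–Hiyama (Barbier-type) allylation of aldehydes by 2-(bromomethyl)acrylates and 3-(bromomethyl)butenolides, including its macrocyclic variants. The ten-membered carbocycle closes by carbonyl addition (10-exo-trig on C8=O), the lactone ring being already in place. C7 should be set by attack on the butenolide face anti to the C5 substituent on C6 (6,7-trans lactone), and C8 by the ring-fixed allyl geometry (C6 trans to C13 across C7=C11), which in the chair gives the anti relation of C6 and O8 along C9–C8–C7–C11. The non-chelating C9 silyl ether should direct the same aldehyde face in the Felkin–Anh sense (O8/O9 anti). The step needs γ- over α-attack, secured by the cyclic chromium transition state, and ring closure over oligomerisation, secured by slow addition at high dilution and by the two cis-configured trisubstituted alkenes that fold the chain.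

Step 23
Reactants: 32 germacranolide C8 alcohol; 33 (R)-2-methylbutanoic acid
Product: 34 C8 (R)-2-methylbutanoate (6R,7S,8R,9S; O9 TBS; O14 TBS; O15 TBDPS)
Conditions: DCC, DMAP, CH2Cl2, 0 °C → rt
Reagents that add atoms: none
Why: Steglich esterification of the only free hydroxyl installs the side chain, and the α-stereocentre of the simple α-alkyl acid should survive carbodiimide activation at low temperature.

Step 24
Reactants: 34 C8 ester
Product: 35 C14 primary allylic alcohol (O9 TBS and O15 TBDPS retained)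
Conditions: HF·pyridine, pyridine, THF, 0 °C
Reagents that add atoms: none
Why: Buffered fluoride cleaves the primary allylic tert-butyldimethylsilyl ether much faster than the hindered secondary one at C9 and the tert-butyldiphenylsilyl ether at C15.

Step 25
Reactants: 35 C14 alcohol
Product: 36 C14 enal (O9 TBS and O15 TBDPS retained)
Conditions: activated MnO2, CH2Cl2, rt
Reagents that add atoms: none
Why: MnO2 oxidises the only free allylic alcohol to the conjugated aldehyde on C10 without affecting the methylene lactone or the ester.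

Step 26
Reactants: 36 C14 enal
Product: 37 CNP0331447.12
Conditions: HF·pyridine (excess), THF, 0 °C → rt
Reagents that add atoms: none
Why: Acidic fluoride removes the remaining two silyl ethers, and its non-basic nature should avoid acyl migration from O8 to O9 and addition to the methylene lactone.

## Compound list

1 | 2-butyne-1,4-diol | OCC#CCO | starting material
2 | 4-(tert-butyldiphenylsilyloxy)but-2-yn-1-ol | OCC#CCO[Si](c1ccccc1)(c1ccccc1)C(C)(C)C | intermediate
3 | sodium alkenylalanate from 2 (five-membered O6–Al–C4 chelate, two 2-methoxyethoxy groups on Al) | [Na+].COCCO[Al-]1(OCCOC)OCC=C1CO[Si](c1ccccc1)(c1ccccc1)C(C)(C)C | intermediate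
4 | (Z)-4-(tert-butyldiphenylsilyloxy)-3-iodobut-2-en-1-ol (I cis to CH2OH) | OC/C=C(\I)CO[Si](c1ccccc1)(c1ccccc1)C(C)(C)C | intermediate
5 | (Z)-4-(tert-butyldiphenylsilyloxy)-3-iodobut-2-enal | O=C/C=C(\I)CO[Si](c1ccccc1)(c1ccccc1)C(C)(C)C | intermediate
6 | (3S,4Z)-6-(tert-butyldiphenylsilyloxy)-5-iodohexa-1,4-dien-3-ol (6S carbinol of the C7–C6–C5=C4–C15 unit) | C=C[C@H](O)/C=C(\I)CO[Si](c1ccccc1)(c1ccccc1)C(C)(C)C | intermediate
7 | 4-(tert-butyldimethylsilyloxy)but-2-yn-1-ol | OCC#CCO[Si](C)(C)C(C)(C)C | intermediate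
8 | sodium alkenylalanate from 7 | [Na+].COCCO[Al-]1(OCCOC)OCC=C1CO[Si](C)(C)C(C)(C)C | intermediate
9 | (Z)-4-(tert-butyldimethylsilyloxy)-3-iodobut-2-en-1-ol | OC/C=C(\I)CO[Si](C)(C)C(C)(C)C | intermediate
10 | (Z)-4-(tert-butyldimethylsilyloxy)-3-iodobut-2-enal | O=C/C=C(\I)CO[Si](C)(C)C(C)(C)C | intermediate
11 | (Z)-tert-butyl[(2-iodopenta-2,4-dien-1-yl)oxy]dimethylsilane (I cis to the vinyl group) | C=C/C=C(\I)CO[Si](C)(C)C(C)(C)C | intermediate
12 | 2-chloro-N-methoxy-N-methylacetamide | CON(C)C(=O)CCl | starting material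
13 | 4-methoxybenzyl alcohol | COc1ccc(CO)cc1 | starting material
14 | N-methoxy-2-[(4-methoxybenzyl)oxy]-N-methylacetamide | CON(C)C(=O)COCc1ccc(OC)cc1 | intermediate
15 | (Z)-dienyllithium from 11 (Li in place of I) | C=C/C=C(\[Li])CO[Si](C)(C)C(C)(C)C | intermediate
16 | (3Z)-3-[(tert-butyldimethylsilyloxy)methyl]-1-[(4-methoxybenzyl)oxy]hexa-3,5-dien-2-one (C9 ketone cis to the vinyl group) | C=C/C=C(\C(=O)COCc1ccc(OC)cc1)CO[Si](C)(C)C(C)(C)C | intermediate
17 | (2S,3Z)-3-[(tert-butyldimethylsilyloxy)methyl]-1-[(4-methoxybenzyl)oxy]hexa-3,5-dien-2-ol (9S) | C=C/C=C(\[C@H](O)COCc1ccc(OC)cc1)CO[Si](C)(C)C(C)(C)C | intermediate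
18 | (9S)-diene, O9 TBS ether of 17 | C=C/C=C(\[C@H](O[Si](C)(C)C(C)(C)C)COCc1ccc(OC)cc1)CO[Si](C)(C)C(C)(C)C | intermediate
19 | 9-alkyl-9-BBN from 18 (boron on C3) | COc1ccc(COC[C@@H](O[Si](C)(C)C(C)(C)C)/C(CO[Si](C)(C)C(C)(C)C)=C\CCB2C3CCCC2CCC3)cc1 | intermediate
20 | (6S,9S)-coupled dienol (free C6–OH, vinyl on C6) | COc1ccc(COC[C@@H](O[Si](C)(C)C(C)(C)C)/C(CO[Si](C)(C)C(C)(C)C)=C\CC/C(CO[Si](c2ccccc2)(c2ccccc2)C(C)(C)C)=C\[C@@H](O)C=C)cc1 | intermediate
21 | ethyl 2-(hydroxymethyl)acrylate | C=C(CO)C(=O)OCC | starting material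
22 | 2-(hydroxymethyl)acrylic acid | C=C(CO)C(=O)O | intermediate
23 | triethylsilyl 2-[(triethylsilyloxy)methyl]acrylate | C=C(CO[Si](CC)(CC)CC)C(=O)O[Si](CC)(CC)CC | intermediate
24 | 2-[(triethylsilyloxy)methyl]acrylic acid | C=C(CO[Si](CC)(CC)CC)C(=O)O | intermediate
25 | (6S,9S)-O6 acrylate of 20 | COc1ccc(COC[C@@H](O[Si](C)(C)C(C)(C)C)/C(CO[Si](C)(C)C(C)(C)C)=C\CC/C(CO[Si](c2ccccc2)(c2ccccc2)C(C)(C)C)=C\[C@@H](OC(=O)C(=C)CO[Si](CC)(CC)CC)C=C)cc1 | intermediate
26 | (6R,9S)-butenolide, C13–OTES | COc1ccc(COC[C@@H](O[Si](C)(C)C(C)(C)C)/C(CO[Si](C)(C)C(C)(C)C)=C\CC/C(CO[Si](c2ccccc2)(c2ccccc2)C(C)(C)C)=C\[C@H]2OC(=O)C(CO[Si](CC)(CC)CC)=C2)cc1 | intermediate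
27 | (6R,9S)-3-(hydroxymethyl)butenolide | COc1ccc(COC[C@@H](O[Si](C)(C)C(C)(C)C)/C(CO[Si](C)(C)C(C)(C)C)=C\CC/C(CO[Si](c2ccccc2)(c2ccccc2)C(C)(C)C)=C\[C@H]2OC(=O)C(CO)=C2)cc1 | intermediate
28 | (6R,9S)-3-(bromomethyl)butenolide, O8 PMB | COc1ccc(COC[C@@H](O[Si](C)(C)C(C)(C)C)/C(CO[Si](C)(C)C(C)(C)C)=C\CC/C(CO[Si](c2ccccc2)(c2ccccc2)C(C)(C)C)=C\[C@H]2OC(=O)C(CBr)=C2)cc1 | intermediate
29 | (6R,9S)-3-(bromomethyl)butenolide, C8 primary alcohol | OC[C@@H](O[Si](C)(C)C(C)(C)C)/C(CO[Si](C)(C)C(C)(C)C)=C\CC/C(CO[Si](c1ccccc1)(c1ccccc1)C(C)(C)C)=C\[C@H]1OC(=O)C(CBr)=C1 | intermediate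
30 | (6R,9S)-seco-aldehyde (C8 aldehyde, C13 bromide) | O=C[C@@H](O[Si](C)(C)C(C)(C)C)/C(CO[Si](C)(C)C(C)(C)C)=C\CC/C(CO[Si](c1ccccc1)(c1ccccc1)C(C)(C)C)=C\[C@H]1OC(=O)C(CBr)=C1 | intermediate
31 | allylchromium dichloride from 30 (Cr on C13) | O=C[C@@H](O[Si](C)(C)C(C)(C)C)/C(CO[Si](C)(C)C(C)(C)C)=C\CC/C(CO[Si](c1ccccc1)(c1ccccc1)C(C)(C)C)=C\[C@H]1OC(=O)C(C[Cr](Cl)Cl)=C1 | intermediate
32 | germacranolide core, free C8–OH (O9 TBS, O14 TBS, O15 TBDPS) | C=C1C(=O)O[C@@H]2/C=C(/CO[Si](c3ccccc3)(c3ccccc3)C(C)(C)C)CC/C=C(/CO[Si](C)(C)C(C)(C)C)[C@H](O[Si](C)(C)C(C)(C)C)[C@H](O)[C@@H]12 | intermediate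
33 | (R)-2-methylbutanoic acid | CC[C@@H](C)C(=O)O | starting material
34 | C8 (R)-2-methylbutanoate of 32 | C=C1C(=O)O[C@@H]2/C=C(/CO[Si](c3ccccc3)(c3ccccc3)C(C)(C)C)CC/C=C(/CO[Si](C)(C)C(C)(C)C)[C@H](O[Si](C)(C)C(C)(C)C)[C@H](OC(=O)[C@H](C)CC)[C@@H]12 | intermediate
35 | C14 alcohol (O9 TBS, O15 TBDPS) | C=C1C(=O)O[C@@H]2/C=C(/CO[Si](c3ccccc3)(c3ccccc3)C(C)(C)C)CC/C=C(/CO)[C@H](O[Si](C)(C)C(C)(C)C)[C@H](OC(=O)[C@H](C)CC)[C@@H]12 | intermediate
36 | C14 aldehyde (O9 TBS, O15 TBDPS) | C=C1C(=O)O[C@@H]2/C=C(/CO[Si](c3ccccc3)(c3ccccc3)C(C)(C)C)CC/C=C(/C=O)[C@H](O[Si](C)(C)C(C)(C)C)[C@H](OC(=O)[C@H](C)CC)[C@@H]12 | intermediate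
37 | CNP0331447.12 | C=C1C(=O)O[C@@H]2/C=C(/CO)CC/C=C(/C=O)[C@H](O)[C@H](OC(=O)[C@H](C)CC)[C@@H]12 | target

## Step count and risks

Total step count: 26. Longest linear sequence: 19 steps (1 → 7 → 9 → 10 → 11 → 16 → 17 → 18 → 20 → 25 → 26 → 27 → 28 → 29 → 30 → 32 → 34 → 35 → 36 → 37).

Steps most likely to fail:

1. Step 22. Intermolecular allylation may outrun ring closure, the allylchromium may be protonated before it reaches the aldehyde, the aldehyde may add on the wrong face of the butenolide, or the lactone may migrate from O6 to the new O8 alkoxide. The fallback makes the same C7–C8 bond between two fragments and closes the ring at C3–C4 instead; it sets out from 6, 24 and 18 and comes back at 32. Compound 6 would be esterified with 24 (DCC, DMAP) to the iodo-diene acrylate F1 and closed with the second-generation Grubbs catalyst to the iodo-butenolide silyl ether F2. PPTS/MeOH would give the hydroxymethyl butenolide F3, and CBr4/PPh3 the bromomethyl butenolide F4. Compound 18 would be taken by DDQ to the C8 alcohol F5 and by Dess–Martin oxidation to the C8 aldehyde F6. Zinc-mediated Barbier allylation of F6 with F4 (Zn dust, THF/aq. NH4Cl) would give the open-chain homoallylic alcohol F7 through the same chair transition state. Hydroboration of its terminal diene alkene with 9-BBN would give the alkylborane F8, and intramolecular B-alkyl Suzuki coupling with the C4 iodide (Pd(dppf)Cl2, AsPh3, K3PO4, DMF, high dilution) would close the ten-membered ring to 32.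

2. Step 17. Metathesis may go astray by closure of the C7 alkylidene onto the C1=C10 alkene (seven-membered ring), by dimerisation, or by slow turnover on the α-substituted acrylate. The fallback builds the butenolide by carbonylation without metathesis; it sets out from 5 and 19 and comes back at 26. Aldehyde 5 would be alkynylated with triethyl(prop-2-yn-1-yloxy)silane under Zn–ProPhenol catalysis (Me2Zn, toluene; the ligand enantiomer that gives the R carbinol) to the propargylic alcohol F9. B-alkyl Suzuki coupling of F9 with borane 19 would give the coupled propargylic alcohol F10. Hydroxyl-directed trans-hydroalumination with NaAlH2(OCH2CH2OCH3)2 would give the cyclic alanate F11, and iodine the (Z)-γ-hydroxy vinyl iodide F12. Carbonylative lactonisation (Pd(PPh3)2Cl2 cat., CO 1 atm, K2CO3, THF) would then close the lactone to 26.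

3. Step 10. The Z-configured dienone may lose its alkene geometry, take up nucleophiles at the diene terminus during work-up, or equilibrate with its 2H-pyran valence isomer, and the dienyllithium may decompose before acylation. The fallback forms the carbinol directly and avoids the ketone; it sets out from 11 and 14 and comes back at 17. Amide 14 would be reduced with i-Bu2AlH at −78 °C to [(4-methoxybenzyl)oxy]acetaldehyde F13. A Nozaki–Hiyama–Kishi coupling of 11 with F13 (CrCl2, NiCl2 cat., chiral oxazoline–sulfonamide ligand, Et3N, THF; the ligand enantiomer that gives the 9S alcohol) would then give 17 without passing through 16.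

Further compounds

F1 | step 22 | O6 2-[(triethylsilyloxy)methyl]acrylate of 6 | C=C[C@H](OC(=O)C(=C)CO[Si](CC)(CC)CC)/C=C(\I)CO[Si](c1ccccc1)(c1ccccc1)C(C)(C)C
F2 | step 22 | (6S)-iodo-butenolide C13 triethylsilyl ether | CC[Si](CC)(CC)OCC1=C[C@@H](/C=C(\I)CO[Si](c2ccccc2)(c2ccccc2)C(C)(C)C)OC1=O
F3 | step 22 | (6S)-iodo-butenolide C13 alcohol | OCC1=C[C@@H](/C=C(\I)CO[Si](c2ccccc2)(c2ccccc2)C(C)(C)C)OC1=O
F4 | step 22 | (6S)-iodo-butenolide C13 bromide | BrCC1=C[C@@H](/C=C(\I)CO[Si](c2ccccc2)(c2ccccc2)C(C)(C)C)OC1=O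
F5 | step 22 | (9S)-diene C8 alcohol | C=C/C=C(\[C@H](O[Si](C)(C)C(C)(C)C)CO)CO[Si](C)(C)C(C)(C)C
F6 | step 22 | (9S)-diene C8 aldehyde | C=C/C=C(\[C@H](O[Si](C)(C)C(C)(C)C)C=O)CO[Si](C)(C)C(C)(C)C
F7 | step 22 | open-chain Barbier adduct (methylene lactone, C8–OH, C4 iodide, terminal diene) | C=C1C(=O)O[C@H](/C=C(\I)CO[Si](c2ccccc2)(c2ccccc2)C(C)(C)C)[C@H]1[C@@H](O)[C@@H](O[Si](C)(C)C(C)(C)C)/C(CO[Si](C)(C)C(C)(C)C)=C\C=C
F8 | step 22 | C3 alkyl-9-BBN borane of F7 | C=C1C(=O)O[C@H](/C=C(\I)CO[Si](c2ccccc2)(c2ccccc2)C(C)(C)C)[C@H]1[C@@H](O)[C@@H](O[Si](C)(C)C(C)(C)C)/C(CO[Si](C)(C)C(C)(C)C)=C\CCB1C2CCCC1CCC2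
F9 | step 17 | (R)-propargylic alcohol from 5 | CC[Si](CC)(CC)OCC#C[C@H](O)/C=C(\I)CO[Si](c1ccccc1)(c1ccccc1)C(C)(C)C
F10 | step 17 | coupled propargylic alcohol | COc1ccc(COC[C@@H](O[Si](C)(C)C(C)(C)C)/C(CO[Si](C)(C)C(C)(C)C)=C\CC/C(CO[Si](c2ccccc2)(c2ccccc2)C(C)(C)C)=C\[C@@H](O)C#CCO[Si](CC)(CC)CC)cc1
F11 | step 17 | sodium cyclic alanate of F10 (O6–Al–C11 chelate) | [Na+].COc1ccc(COC[C@@H](O[Si](C)(C)C(C)(C)C)/C(CO[Si](C)(C)C(C)(C)C)=C\CC/C(CO[Si](c2ccccc2)(c2ccccc2)C(C)(C)C)=C\[C@H]2O[Al-](OCCOC)(OCCOC)C(CO[Si](CC)(CC)CC)=C2)cc1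
F12 | step 17 | (Z)-γ-hydroxy vinyl iodide (I on C11 cis to C6) | COc1ccc(COC[C@@H](O[Si](C)(C)C(C)(C)C)/C(CO[Si](C)(C)C(C)(C)C)=C\CC/C(CO[Si](c2ccccc2)(c2ccccc2)C(C)(C)C)=C\[C@@H](O)/C=C(\I)CO[Si](CC)(CC)CC)cc1
F13 | step 10 | [(4-methoxybenzyl)oxy]acetaldehyde | COc1ccc(COCC=O)cc1
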